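## Structural features

Abietane numbering is used throughout. The target is a 19,20-lactonised abietane: carbocyclic rings A (C1–C5, C10) and B (C5–C10) are trans-fused at C5–C10, and a benzenoid ring C (C8, C9, C11–C14) is fused to ring B at C8–C9. Ring C is hexasubstituted (C11–OH, C12–OMe, C13–isopropyl, C14–OH), with C8 carrying the C7 aryl ketone and C9 bonded to the quaternary C10. A δ-lactone (C4–C19(=O)–O–C20H2–C10) bridges ring A 1,3-diaxially, so ring A and the lactone form a 3-oxabicyclo[3.3.1]nonan-2-one with C4 and C10 as bridgeheads and C5 as the one-carbon bridge. The stereocentres C4 (S), C5 (R) and C10 (R) are contiguous; C4 and C10 are quaternary, and H-5 is anti to C20. The fragile groups are the p-hydroquinone (C11/C14, easily oxidised to the quinone under air or base) and the enolisable C6 methylene; the lactone is neopentyl on both sides and robust. The real difficulty is the cis-diaxial quaternary pair C4/C10 locked by the lactone together with the trans fusion at C5, and the attachment of a fully substituted arene to C10. The key step exploits the fact that C10 bears no hydrogen and is flanked in ring B by C5 and C9. Written as a cyclohexa-2,5-dienone (C7 carbonyl), ring B makes C10 a prochiral centre with two enantiotopic enone arms, and a C20–O–C19 ester tether can deliver C4 to C5 only on the face that carries C20, which is exactly the trans A/B relationship.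

## Logic of the disconnections

**21 to 14 and 19.** Cut C9–C11 and C8–C14, the two bonds that join ring C to ring B. All four substituents of ring C and both phenolic oxygens then come from one four-carbon furan, and the oxidation-prone arene is never carried through the stereochemical steps. 21 is reduced to a tricyclic enone core and a three-step furan. The forward step must join the nucleophilic terminus of 19 to the β-carbon C9 and must reach the hydroquinone oxidation level, which the bromine of 14 provides.

**14 to 12.** Cut C8–Br. The halogen is only an oxidation-level and activating device. The forward step must brominate the enone at C8 without touching C6.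

**12 to 9.** Cut C3–C4 (closing ring A) and the C18–H bond. C4 becomes a lactone enolate carbon generated regiospecifically by hydride addition to a methylidene, and the chloropropyl arm on C10 is the electrophile. Ring A and the last stereocentre are removed. The forward step needs the enolate to form only at C4, which is why the ring B ketone is masked, and a 6-exo-tet closure to the bicyclo[3.3.1] skeleton. The bridge geometry allows only the required C4 configuration.

**9 to 8.** Cut O–Si. This is a protecting operation that hides the enone from the hydride. It needs regioselective enolisation, and C6 is the only enolisable position.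

**8 to 7 (key).** Cut C4–C5. In one sentence, the route is a phosphine-catalysed Rauhut–Currier desymmetrisation of the Birch-derived, acrylate-tethered prochiral cyclohexadienone 7. It removes both the C5 and C10 stereocentres and the lactone ring, leaving an achiral dienone. The forward step needs enantiotopic-group selection by the catalyst; the relative configuration is enforced by the tether.

**7 to 1, 2 and 5.** Cut the C7 carbonyl oxygen (from the doubly allylic CH2 of 6), the ester C–O bond (4 plus 5), the C20 oxidation level (3 to 4) and the C10–C1 bond (Birch reductive alkylation of 1 with 2). The quaternary carbon is made on an aromatic ring with no stereochemistry at stake. The forward steps need ipso-alkylation at the bromide end of 2 and oxidation at the only activated methylene.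

**19 to 15.** Cut O–Si (19 to 18), O–CH3 (18 to 17) and the lactone C–O bond (17 to 15 by way of 16). This is the classical tetronic acid construction. It needs γ-bromination of the keto ester and O-methylation at the 4-oxygen.

## Other disconnections considered

**Alternative 1:** The first idea is a polyene bicyclisation that cuts C4–C5 and C9–C10. The forward key step would be an oxidative radical (Mn(OAc)3/Cu(OAc)2) or cationic cyclisation of the aryl keto ester A1 to close rings A and B. The chosen plan is preferred for four reasons: A1 needs a geometrically defined C20-oxygenated trisubstituted alkene; the terminating position C9 lies next to the C11 methoxy group on an arene that is itself easily oxidised; the product carries a C3 ketone to be removed and lacks the C7 ketone, which would have to be introduced by benzylic oxidation beside an electron-rich ring and a benzylic isopropyl group; and absolute control would require an auxiliary. These add several corrective steps.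

**Alternative 2:** A Robinson-type annulation that cuts C1–C10 and C4–C5. The forward key step would be a proline-catalysed Hajos–Parrish annulation of a 2-(benzyloxymethyl)cyclohexane-1,3-dione with ethyl vinyl ketone to give the enedione A2, followed by reductive carboxylation/methylation at C4 and ring C construction from a C9 alkenyl-lithium and a cyclobutenedione. The chosen plan is preferred because A2 still needs C3 deoxygenation, C4 quaternisation and C7 oxidation; the 2-(alkoxymethyl)-1,3-dione is prone to loss of formaldehyde; and an alkenyl-lithium at C9 is incompatible with the lactone, which forces protecting-group traffic.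

**Alternative 3:** A quinone Diels–Alder reaction that cuts C7–C8 and C9–C10. The forward key step would be cycloaddition of quinone A3 with the ring A vinylcyclohexene A4, delivering the hydroquinone oxidation level directly. The chosen plan is preferred because the C10=C5 diene cannot carry the lactone (bridgehead alkene), so the facial selectivity at C10 depends on whether methyl or ester at C4 sits pseudoaxial, for which there is no clear bias. In addition, the regiochemistry rests on the small electronic difference between the two quinone carbonyls, and C5 and the C7 ketone would have to be set afterwards.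

Key step: step 5

Assumption: the sense of induction of the aminophosphine in step 5 is not assigned in advance; of the two enantiomers of the valine-derived catalyst (each from the corresponding valinol), the one that favours 8 is used.

## Route

Step 1
Reactants: 1 benzoic acid; 2 1-bromo-3-chloropropane
Product: 3 1-(3-chloropropyl)cyclohexa-2,5-diene-1-carboxylic acid
Conditions: Li, NH3(l), THF, −78 °C; then 2, −78 → −33 °C; aq. HCl
Reagents that add atoms: none
Why: Birch reductive alkylation: the benzoate is reduced to the cross-conjugated carboxylate dienolate, which is alkylated at the ipso carbon (C10) by the more reactive bromide end of 2.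

Step 2
Reactants: 3 1-(3-chloropropyl)cyclohexa-2,5-diene-1-carboxylic acid
Product: 4 [1-(3-chloropropyl)cyclohexa-2,5-dien-1-yl]methanol
Conditions: LiAlH4, Et2O, 0 °C; NaOH/H2O work-up
Reagents that add atoms: none
Why: Hydride reduction of the acid to the neopentyl alcohol (C20); isolated alkenes and the primary chloride should be inert at 0 °C.

Step 3
Reactants: 4 [1-(3-chloropropyl)cyclohexa-2,5-dien-1-yl]methanol; 5 prop-2-enoyl chloride
Product: 6 [1-(3-chloropropyl)cyclohexa-2,5-dien-1-yl]methyl prop-2-enoate
Conditions: Et3N, DMAP (cat.), CH2Cl2, 0 °C
Reagents that add atoms: none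
Why: O-Acylation of the primary alcohol installs C19, C4 and C18 as the acrylate tether.

Step 4
Reactants: 6 [1-(3-chloropropyl)cyclohexa-2,5-dien-1-yl]methyl prop-2-enoate
Product: 7 [1-(3-chloropropyl)-4-oxocyclohexa-2,5-dien-1-yl]methyl prop-2-enoate
Conditions: CrO3, 3,5-dimethylpyrazole, CH2Cl2, −20 °C
Reagents that add atoms: chromium trioxide, O=[Cr](=O)=O
Why: Allylic oxidation at the only activated position, the doubly allylic CH2 (C7), should give the cross-conjugated dienone; the substrate is symmetric, so no regiochemical question arises.

Step 5
Reactants: 7 [1-(3-chloropropyl)-4-oxocyclohexa-2,5-dien-1-yl]methyl prop-2-enoate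
Product: 8 (4aR,8aS)-8a-(3-chloropropyl)-4-methylidene-4a,5-dihydro-1H-isochromene-3,6(4H,8aH)-dione
Conditions: N-[1-(diphenylphosphanyl)-3-methylbutan-2-yl]-3,5-bis(trifluoromethyl)benzamide (10 mol%, the enantiomer that delivers 8), CHCl3, 0 → 23 °C
Reagents that add atoms: none
Why: Rauhut–Currier reaction: the phosphine adds to the unhindered acrylate terminus (C18) rather than to the dienone, whose β-carbons are shielded by quaternary C10; the ester enolate (C4) then closes onto C5 by intramolecular Michael addition in a 6-exo-trig mode to form the δ-lactone, and proton transfer with β-elimination of the phosphine leaves the C4=C18 methylidene. The closest known reaction type is the enantioselective intramolecular Rauhut–Currier desymmetrisation of acrylate-tethered 4,4-disubstituted cyclohexa-2,5-dienones to bicyclic α-methylene lactones with amino-acid-derived phosphines. C5 is controlled by the tether: C4 can reach C5 only on the face of ring B that carries C20, which gives the cis-fused lactone and places H-5 anti to C20, the trans A/B relationship of 21. C10 becomes stereogenic because the catalyst, hydrogen-bonded through its amide N–H to the dienone carbonyl, selects one of the two enantiotopic enone arms. The step needs chemoselectivity (acrylate as nucleophile precursor, dienone as acceptor), secured by sterics, and enantiotopic-group selectivity, secured by the bifunctional catalyst. The untouched enone (C8=C9–C7=O) remains as the handle for ring C.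

Step 6
Reactants: 8 (4aR,8aS)-8a-(3-chloropropyl)-4-methylidene-4a,5-dihydro-1H-isochromene-3,6(4H,8aH)-dione
Product: 9 (4aR,8aS)-6-[(tert-butyldimethylsilyl)oxy]-8a-(3-chloropropyl)-4-methylidene-4a,8a-dihydro-1H-isochromen-3(4H)-one
Conditions: TBSOTf, Et3N, CH2Cl2, −78 → 0 °C
Reagents that add atoms: tert-butyldimethylsilyl trifluoromethanesulfonate, CC(C)(C)[Si](C)(C)OS(=O)(=O)C(F)(F)F
Why: Soft enolisation of the ketone can occur only towards C6 (C10 is quaternary), giving the cross-conjugated silyl dienol ether; this masks the enone so that the hydride of step 7 meets only the α-methylene lactone.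

Step 7
Reactants: 9 (4aR,8aS)-6-[(tert-butyldimethylsilyl)oxy]-8a-(3-chloropropyl)-4-methylidene-4a,8a-dihydro-1H-isochromen-3(4H)-one
Product: 12 (4S,4aR,8aS)-4-methyl-4a,5-dihydro-1H-4,8a-propanoisochromene-3,6(4H)-dione, via lithium lactone enolate 10 (not isolated), via tricyclic silyl dienol ether 11 (not isolated)
Conditions: LiBH(s-Bu)3, THF, −78 °C; then HMPA, NaI (cat.), −78 → 40 °C; then 1 M HCl, THF, 0 °C
Reagents that add atoms: none
Why: Reductive alkylation: conjugate hydride addition to the methylidene creates the C18 methyl and the C4 lactone enolate regiospecifically, which closes ring A by 6-exo-tet displacement of the chloride on the arm at C10. The bicyclo[3.3.1] bridge allows bond formation only on the face of C4 syn to C1, so C4 is set with the methyl exo; acid then unmasks the C8=C9–C7=O enone.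

Step 8
Reactants: 12 (4S,4aR,8aS)-4-methyl-4a,5-dihydro-1H-4,8a-propanoisochromene-3,6(4H)-dione
Product: 14 (4S,4aR,8aR)-7-bromo-4-methyl-4a,5-dihydro-1H-4,8a-propanoisochromene-3,6(4H)-dione, via trans-dibromide 13 (not isolated)
Conditions: Br2, CH2Cl2, 0 °C; then Et3N, 0 → 23 °C
Reagents that add atoms: bromine, BrBr
Why: Bromine addition to the enone followed by dehydrobromination through the acidic C8–H gives the 2-bromoenone (Br on C8), a more reactive 2π partner that also carries the oxidation level needed for aromatisation.

Step 9
Reactants: 15 ethyl 2-acetyl-3-methylbutanoate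
Product: 17 4-hydroxy-3-(propan-2-yl)furan-2(5H)-one, via 4-bromo keto ester 16 (not isolated)
Conditions: Br2, CHCl3, 0 → 23 °C; then neat, 130 °C
Reagents that add atoms: none
Why: Classical tetronic acid synthesis: HBr-equilibrated bromination gives the 4-bromo keto ester, which lactonises on heating through attack of the ester carbonyl oxygen on CH2Br with loss of bromoethane.

Step 10
Reactants: 17 4-hydroxy-3-(propan-2-yl)furan-2(5H)-one
Product: 18 4-methoxy-3-(propan-2-yl)furan-2(5H)-one
Conditions: MeOH, H2SO4 (cat.), reflux
Reagents that add atoms: methanol, CO
Why: Acid-catalysed vinylogous esterification of the tetronic acid should give the thermodynamically preferred 4-methoxy butenolide.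

Step 11
Reactants: 18 4-methoxy-3-(propan-2-yl)furan-2(5H)-one
Product: 19 tert-butyl{[4-methoxy-3-(propan-2-yl)furan-2-yl]oxy}dimethylsilane
Conditions: TBSOTf, Et3N, CH2Cl2, 0 °C
Reagents that add atoms: tert-butyldimethylsilyl trifluoromethanesulfonate, CC(C)(C)[Si](C)(C)OS(=O)(=O)C(F)(F)F
Why: O-Silylation of the butenolide with deprotonation at C5 gives the aromatic 2-silyloxyfuran, an electron-rich diene whose unsubstituted C5 is its most nucleophilic terminus.

Step 12
Reactants: 14 (4S,4aR,8aR)-7-bromo-4-methyl-4a,5-dihydro-1H-4,8a-propanoisochromene-3,6(4H)-dione; 19 tert-butyl{[4-methoxy-3-(propan-2-yl)furan-2-yl]oxy}dimethylsilane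
Product: 21 (4S,5R,10R)-11,14-dihydroxy-12-methoxy-7-oxoabieta-8,11,13-trien-19,20-olide, via oxanorbornene cycloadduct 20 (not isolated)
Conditions: PhMe, 90 °C, sealed tube, argon; then TBAF, THF, 0 → 23 °C; aq. NH4Cl/Na2S2O4 work-up
Reagents that add atoms: none
Why: Diels–Alder reaction of a 2-silyloxyfuran with a 2-bromoenone used as an ynone equivalent: furan C5 (vinylogous to the silyloxy group and adjacent to OMe) bonds to the β-carbon C9 and furan C2 to C8, so the furan carbons become C11, C12 (OMe), C13 (isopropyl) and C14. Fluoride removes the silyl group and opens the bridged ketal to the C14 ketone and C11 alkoxide; base-mediated loss of HBr and tautomerisation should then give the hydroquinone with the ring oxygen of the furan as the C11 hydroxyl.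

## Compound list

1 | benzoic acid | OC(=O)c1ccccc1 | starting material
2 | 1-bromo-3-chloropropane | ClCCCBr | starting material
3 | 1-(3-chloropropyl)cyclohexa-2,5-diene-1-carboxylic acid | OC(=O)C1(CCCCl)C=CCC=C1 | intermediate
4 | [1-(3-chloropropyl)cyclohexa-2,5-dien-1-yl]methanol | OCC1(CCCCl)C=CCC=C1 | intermediate
5 | prop-2-enoyl chloride (acryloyl chloride) | C=CC(=O)Cl | starting material
6 | [1-(3-chloropropyl)cyclohexa-2,5-dien-1-yl]methyl prop-2-enoate | C=CC(=O)OCC1(CCCCl)C=CCC=C1 | intermediate
7 | [1-(3-chloropropyl)-4-oxocyclohexa-2,5-dien-1-yl]methyl prop-2-enoate (achiral; C10 prochiral) | C=CC(=O)OCC1(CCCCl)C=CC(=O)C=C1 | intermediate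
8 | (4aR,8aS)-8a-(3-chloropropyl)-4-methylidene-4a,5-dihydro-1H-isochromene-3,6(4H,8aH)-dione (cis-fused; abietane C5 and C10 set) | O=C1C[C@H]2C(=C)C(=O)OC[C@@]2(CCCCl)C=C1 | intermediate
9 | (4aR,8aS)-6-[(tert-butyldimethylsilyl)oxy]-8a-(3-chloropropyl)-4-methylidene-4a,8a-dihydro-1H-isochromen-3(4H)-one | CC(C)(C)[Si](C)(C)OC1=C[C@H]2C(=C)C(=O)OC[C@@]2(CCCCl)C=C1 | intermediate
10 | lithium (4aR,8aS)-6-[(tert-butyldimethylsilyl)oxy]-8a-(3-chloropropyl)-4-methyl-4a,8a-dihydro-1H-isochromen-3-olate (lactone enolate at C4) | CC(C)(C)[Si](C)(C)OC1=C[C@H]2C(C)=C(O[Li])OC[C@@]2(CCCCl)C=C1 | intermediate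
11 | tricyclic silyl dienol ether: the 6-O-TBS dienol ether (C5=C6, C7=C8 in isochromene numbering) of 12, (4S,4aR,8aS) | CC(C)(C)[Si](C)(C)OC1=C[C@@H]2[C@@]3(C=C1)CCC[C@]2(C)C(=O)OC3 | intermediate
12 | (4S,4aR,8aS)-4-methyl-4a,5-dihydro-1H-4,8a-propanoisochromene-3,6(4H)-dione (abietane rings A and B with the 19,20-lactone, C7 ketone, C8=C9) | O=C1C[C@@H]2[C@@]3(C=C1)CCC[C@]2(C)C(=O)OC3 | intermediate
13 | 7,8-dibromo-7,8-dihydro derivative of 12 (trans-dibromide at abietane C8/C9; these two centres not specified) | O=C1C[C@@H]2[C@@]3(C(Br)C1Br)CCC[C@]2(C)C(=O)OC3 | intermediate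
14 | (4S,4aR,8aR)-7-bromo-4-methyl-4a,5-dihydro-1H-4,8a-propanoisochromene-3,6(4H)-dione (Br on abietane C8) | O=C1C[C@@H]2[C@@]3(C=C1Br)CCC[C@]2(C)C(=O)OC3 | intermediate
15 | ethyl 2-acetyl-3-methylbutanoate | CCOC(=O)C(C(C)C)C(C)=O | starting material
16 | ethyl 4-bromo-3-oxo-2-(propan-2-yl)butanoate | CCOC(=O)C(C(C)C)C(=O)CBr | intermediate
17 | 4-hydroxy-3-(propan-2-yl)furan-2(5H)-one | CC(C)C1=C(O)COC1=O | intermediate
18 | 4-methoxy-3-(propan-2-yl)furan-2(5H)-one | COC1=C(C(C)C)C(=O)OC1 | intermediate
19 | tert-butyl{[4-methoxy-3-(propan-2-yl)furan-2-yl]oxy}dimethylsilane | COc1coc(O[Si](C)(C)C(C)(C)C)c1C(C)C | intermediate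
20 | Diels–Alder adduct of 14 and 19: 7-oxabicyclo[2.2.1]hept-2-ene (bridgeheads C11–H and C14–OTBS) fused to ring B at C8(Br)–C9(H); the four new centres are transient and not specified | O=C1C[C@@H]2[C@@]3(C4C1(Br)C1(O[Si](C)(C)C(C)(C)C)OC4C(OC)=C1C(C)C)CCC[C@]2(C)C(=O)OC3 | intermediate
21 | (4S,5R,10R)-11,14-dihydroxy-12-methoxy-7-oxoabieta-8,11,13-trien-19,20-olide (CNP0159814.2) | COc1c(O)c2c(c(O)c1C(C)C)C(=O)C[C@@H]1[C@]23CCC[C@]1(C)C(=O)OC3 | target

## Step count and least certain steps

Total: 12 steps. Longest linear sequence: 9 steps (steps 1–8 and 12); the furan 19 is made in a 3-step branch (steps 9–11).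

**Step 5 (key).** The most likely failure is poor discrimination between the two enantiotopic enone arms. The CH2–O tether closes a six-membered ring and is more flexible than the five-membered cases on which the catalyst class is known, and closure through the less populated s-cis ester rotamer may be slow enough for acrylate oligomerisation to compete. Fallback, setting out from 7: a copper hydride reductive Michael cyclisation (Cu(OAc)2, (R)-DTBM-SEGPHOS, tetramethyldisiloxane, t-BuOH, toluene, 0 °C) would turn the acrylate into a copper propionate enolate that closes onto one enone arm under control of the bisphosphine. This would give the cis-fused 4-methyl lactone enone F1 as C4 epimers, both of which are usable. Silylation (TBSOTf, Et3N) would give its silyl dienol ether F2. Deprotonation at C4, the only acidic site (LDA, THF/HMPA, −78 → 23 °C), with intramolecular alkylation returns to the route at 11 and hence 12, replacing steps 5–7.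

**Step 12.** The most likely failure is slow bond formation at C9, which is neopentyl to C10, so that the silyloxyfuran decomposes first. Alternatively the second bond (C8–C14) may not close, leaving an α-bromo ketone that undergoes Favorskii-type rearrangement on fluoride treatment. Fallback, setting out from 12: a Lewis-acid Mukaiyama–Michael addition of 19 (TBSOTf cat., CH2Cl2, −78 °C) forms only the C9–C11 bond and gives the butenolide-substituted silyl enol ether F3. Fluoride (TBAF, THF, −20 °C) releases the C8 enolate regiospecifically for a Dieckmann-type closure onto the butenolide carbonyl, giving the 11-hydroxy triketone F4. Dehydrogenation (DDQ, dioxane, 23 °C) with tautomerisation returns to the route at 21. This replaces steps 8 and 12 by a stepwise polar annulation with a late oxidation.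

**Step 7.** The most likely failure is protonation or O-alkylation of the borane-complexed, fully substituted enolate on warming before the primary chloride is displaced, or competing hydride attack on the C–Cl bond. Fallback, setting out from 9: lithium benzeneselenolate (PhSeH, n-BuLi, THF/HMPA) adds to the methylidene under non-reducing conditions and generates a borane-free lithium enolate that closes ring A, giving the C18-phenylselanyl tricycle F5. Radical deselenation (Bu3SnH, AIBN, PhH, 80 °C) returns to the route at 11, which is hydrolysed to 12 as before.

**Step 4.** The most likely failure is oxidative degradation or oligomerisation of the acrylate during the chromium oxidation. Fallback, setting out from 4: silylation (TBSCl, imidazole) gives the silyl ether F6, the same oxidation gives the dienone silyl ether F7, and acidic desilylation (HF·pyridine, which avoids the alkoxide that could expel formaldehyde and aromatise) gives the hydroxymethyl dienone F8. Acylation with 5 (i-Pr2NEt, CH2Cl2, −20 °C) returns to the route at 7.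

## Further compounds

F1 | step 5 | cis-fused 8a-(3-chloropropyl)-4-methyl-4a,5-dihydro-1H-isochromene-3,6(4H,8aH)-dione, ring-fusion centres as in 8, C4 epimers | O=C1C[C@H]2C(C)C(=O)OC[C@@]2(CCCCl)C=C1
F2 | step 5 | 6-O-tert-butyldimethylsilyl dienol ether of F1 | CC(C)(C)[Si](C)(C)OC1=C[C@H]2C(C)C(=O)OC[C@@]2(CCCCl)C=C1
F3 | step 12 | Michael adduct of 12 and 19: C7 tert-butyldimethylsilyl enol ether (C7=C8) carrying a 4-methoxy-5-oxo-3-(propan-2-yl)-2,5-dihydrofuran-2-yl group on C9, new centres not specified | CC(C)(C)[Si](C)(C)OC1C[C@@H]2[C@@]3(C(C4OC(=O)C(C(C)C)=C4OC)C=1)CCC[C@]2(C)C(=O)OC3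
F4 | step 12 | 11-hydroxy-12-methoxy-7,14-dioxo-8,9,11,14-tetrahydro precursor of 21 (ring C as 4-hydroxycyclohex-2-enone), new centres not specified | O=C1C[C@@H]2[C@@]3(C4C1C(=O)C(C(C)C)=C(OC)C4O)CCC[C@]2(C)C(=O)OC3
F5 | step 7 | 18-(phenylselanyl) analogue of 11 | CC(C)(C)[Si](C)(C)OC1=C[C@@H]2[C@@]3(C=C1)CCC[C@]2(C[Se]c4ccccc4)C(=O)OC3
F6 | step 4 | tert-butyl{[1-(3-chloropropyl)cyclohexa-2,5-dien-1-yl]methoxy}dimethylsilane | CC(C)(C)[Si](C)(C)OCC1(CCCCl)C=CCC=C1
F7 | step 4 | 4-{[(tert-butyldimethylsilyl)oxy]methyl}-4-(3-chloropropyl)cyclohexa-2,5-dien-1-one | CC(C)(C)[Si](C)(C)OCC1(CCCCl)C=CC(=O)C=C1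
F8 | step 4 | 4-(3-chloropropyl)-4-(hydroxymethyl)cyclohexa-2,5-dien-1-one | OCC1(CCCCl)C=CC(=O)C=C1
A1 | alternative 1 | ethyl (6Z)-6-{[(tert-butyldimethylsilyl)oxy]methyl}-2-methyl-3-oxo-9-[2,4,5-trimethoxy-3-(propan-2-yl)phenyl]non-6-enoate | CCOC(=O)C(C)C(=O)CC/C(CO[Si](C)(C)C(C)(C)C)=C/CCc1cc(OC)c(OC)c(C(C)C)c1OC
A2 | alternative 2 | (8aS)-8a-[(benzyloxy)methyl]-5-methyl-3,4,8,8a-tetrahydronaphthalene-1,6(2H,7H)-dione | CC1=C2CCCC(=O)[C@@]2(COCc3ccccc3)CCC1=O
A3 | alternative 3 | 2-methoxy-3-(propan-2-yl)cyclohexa-2,5-diene-1,4-dione | COC1=C(C(C)C)C(=O)C=CC1=O
A4 | alternative 3 | methyl (1S)-3-{[(tert-butyldimethylsilyl)oxy]methyl}-2-ethenyl-1-methylcyclohex-2-ene-1-carboxylate | C=CC1=C(CO[Si](C)(C)C(C)(C)C)CCC[C@]1(C)C(=O)OC
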